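## Structural features

The target is a germacrane-type ten-membered carbocycle (C1–C10). An oxygen bridge from C10 to C3 closes a 3(2H)-furanone (C1 ketone, C2=C3 enol ether, quaternary methyl-bearing C10). C6 and C7 carry a cis-fused α-methylene-γ-butyrolactone (O6–C12, C11=C13). The furanone is conjugated with the (Z)-C4=C5 alkene, and C6–C10 are five contiguous stereocentres (6S,7S,8S,9R,10R) carrying the lactone oxygen, the lactone carbon, a methacrylate on O8, a free hydroxyl on O9 and the bridging oxygen. The threo C8/C9 diol maps onto L-tartaric acid; C10 can be set from C9 and C6/C7 from C8. Fragile points are the two Michael acceptors (C13 methylene much more than the methacrylate), the (Z)-2-methylenoyl unit (can isomerise to E), the O8 ester beside a free O9 hydroxyl (acyl migration), and the lactone, which can move from O6 to O8 when O8 is free. The real difficulty is closing a ten-membered ring that holds a Z alkene, the furanone bridge and the cis lactone without disturbing C6–C10 or C13. The feature exploited is that the furanone is a cyclodehydrated C1/C3 β-diketone bearing the C10 hydroxyl, and the C1 ketone is acidic only at C2 because C10 is quaternary. If C3 is first hung on C2 through sulfur, the C2–C3 bond can be made by an acyl shift from S to C, turning an eleven-membered thiolactone into the carbocycle.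

## Logic of the disconnections

39 ⇒ 38. The O9–H group is traced to its p-methoxybenzyl ether. O9 must stay blocked while O8 is acylated, and neutral oxidative ether cleavage spares the acceptors and avoids acyl migration. The amine must be gone before the oxidant is used.

38 ⇒ 36 ⇒ 34 + 35. C11=C13 is traced to the C13–N bond of the amine adduct, and the O8–acyl bond is cut. 34 has one free hydroxyl, so acylation has no regiochemical question; it must be acylated promptly so the lactone does not move to O8.

34 ⇒ 31. The O10–C3 bond and the C2=C3 unsaturation are removed, giving the C1/C3 diketone with O10 and O8 silylated. O10 must be freed first so that it is the only hydroxyl able to reach a ketone when dehydration starts.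

31 ⇒ 29. The C2–C3 bond is cut and sulfur is inserted between the two carbons. The medium ring then no longer needs an end-to-end closure; 29 is an eleven-membered ring. The forward step needs enolisation at C2 only, C-acylation, a thiophile, and a masked C13.

29 ⇒ 25. The S–C2 bond is cut to a C3 thiocarboxylate and a C2 bromide, both released in one flask. The bromo ketone must not meet a free thiol or secondary amine, and its own tertiary amine must stay protonated or dilute.

25 ⇒ 24 ⇒ 23 ⇒ 21. The C3–S bond, the C13–N bond and the C3 oxidation level are removed in turn. The amine goes on at the carboxylate stage, before any thioester exists. C3 stays an allylic alcohol until the O6–C12 lactone is closed, because a C3 acyl group held Z to O6 would capture O6 as a butenolide.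

21 ⇒ 15 + 19. The C6–C7 and O6–C12 bonds are cut. This is the convergent union and sets C6 and C7 from C8. It needs a (Z)-allyl metal in a chair transition state and a non-coordinating silyl ether on O8, so that the aldehyde enters anti to C9.

19 ⇒ 18 ⇒ 16. The Z geometry is taken from the ring of 16, where the C3 oxygen and the C6 carbonyl are already differentiated.

15 ⇒ 14 ⇒ 12 + 13. The C13–Br bond (with allylic transposition) and the C7–C11 bond are cut; the carbinol centre made in between is destroyed again.

12 ⇒ 11 ⇒ 10 ⇒ 8 ⇒ 7. The C10–CH3 bond and the C10–C1 bond are cut back to an acyl derivative of C10. Methyl must add last and under chelation, which requires an ether (not a silyl ether) on O9. O10 must be capped before C7 becomes an aldehyde, or it would close a lactol.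

7 ⇒ 6 ⇒ 4 ⇒ 3 ⇒ 1. The C2 symmetry of 1 makes the first mono-etherification unambiguous. Hydroxyl-directed reduction then tells the two esters apart: C7 becomes the alcohol and C10 stays an acyl group.

## Other disconnections considered

Alternative 1: The cuts are C1–C10 and O10–C3 in an open chain. Methyl ketone A1 (C7–C10), (Z)-enoic acid A2 (C3–C6) and convertible isocyanide A3 would combine in a Passerini reaction to the α-acyloxy anilide A4.
- In favour: three building blocks and two bonds in one neutral step, and direct access to the tertiary acyloxy centre. Once C2 is attached to C1, a base-induced O-to-C acyl shift is a known furanone synthesis.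
- Against: Passerini reactions of ketones are slow, and C10 would form with only weak induction from C9. C2 is missing from A4. No ring is closed, so the ten-membered ring would still need an end-to-end closure.
- Comparison: Alternative 1 is the better plan in convergence and in steps needed to join C10, O10 and C3 (one step against steps 4–7 plus the later thioester chemistry), and it avoids sulfur reagents. The chosen plan is stronger in control of C10 (chelation, step 6) and is the only one of the two that deals with the medium ring.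

Alternative 2: The cut is C8–C9, leading to dialdehyde A5 with furanone, Z alkene and amine-masked cis lactone complete. [V2Cl3(THF)6]2[Zn2Cl6] would reduce the C9 aldehyde, which chelates divalent vanadium through the ring oxygen on C10; the bound ketyl would add to the C8 aldehyde and close the carbocycle to diol A6.
- In favour: the ring and both carbinol centres form in one step, chelated heterocoupling favours threo diols, and O8/O9 need no protection up to that point.
- Against: C8 and C9 would rest on macrocyclic substrate control. Low-valent vanadium may also reduce the dienone. C7 is epimerisable next to the C8 aldehyde. A6 still needs acylation at O8 only.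
- Comparison: Alternative 2 is the better plan in stereocentres created by the key step (two against none). The two plans are equal in closing the ring late on a fully functionalised substrate. The chosen plan is stronger in stereochemical security (C8/C9 bought, O8/O9 differentiated from step 1) and in mechanism (two-electron alkylation and acyl shift, not a radical coupling beside reducible groups). Step economy is comparable.

Alternative 3: The cuts are C1–C2 and O10–C3. Seco compound A7 has an S-ethyl thioester at C1, a free O10 hydroxyl and a terminal alkyne (C2≡C3) on C4. PdCl2(PPh3)2 and CuI would couple the thioester with the alkyne to the ten-membered ynone A8, and O10 would add 5-endo-dig to C3 to give the protected core A9.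
- In favour: two bonds and both rings in one catalytic operation, the furanone at the right oxidation level, no mask for the methylene, and only three steps afterwards.
- Against: the ring would have to close onto a linear C4–C3≡C2–C1 unit beside a Z alkene. That is a strained cyclodecenyne, so oligomerisation and decarbonylation of the acyl-palladium are expected to compete. Released ethanethiolate would add to the unmasked methylene lactone.
- Comparison: Alternative 3 is the better plan in step economy after ring closure and in avoiding the masking pair. The two plans are equal in using a thioester as acyl donor for the new C–C bond. The chosen plan is stronger in how the ring is closed: an sp3-rich eleven-membered ring by SN2, then a three-atom acyl shift.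

Key step: step 18

Remark (assumptions): 9-fluorenylmethanethiol and 4-methyl-2(5H)-furanone are taken as purchasable; the butenolide is used because the two carbonyls of citraconic anhydride are not reliably differentiated. C11 of the amine adducts forms as a mixture (one epimer drawn) that converges in step 21. The route carries (6S,7S,8S,9R,10R; 4Z) throughout, with C8 and C9 unchanged from L-tartrate.

Abbreviations: TBS = tert-butyldimethylsilyl, TES = triethylsilyl, PMB = 4-methoxybenzyl, Fm = 9-fluorenylmethyl. Atom numbers C1–C13 follow the germacranolide numbering of 39.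

## Route

Step 1
Reactants: 1 diethyl L-tartrate
Product: 3 diethyl (2R,3R)-2-hydroxy-3-[(4-methoxybenzyl)oxy]butanedioate, via stannylene acetal 2 (not isolated)
Conditions: Bu2SnO, PhMe, reflux (−H2O); then PMBCl, CsF, DMF, rt
Reagents that add atoms: 4-methoxybenzyl chloride, COc1ccc(CCl)cc1
Why: Stannylene-acetal activation followed by fluoride-promoted O-alkylation is the standard mono-etherification of a 1,2-diol; the C2 axis of 1 makes the two hydroxyls equivalent, so one mono-ether results and no stereocentre is touched.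

Step 2
Reactants: 3 diethyl (2R,3R)-2-hydroxy-3-[(4-methoxybenzyl)oxy]butanedioate
Product: 4 ethyl (2R,3S)-3,4-dihydroxy-2-[(4-methoxybenzyl)oxy]butanoate
Conditions: BH3·SMe2, NaBH4 (5 mol%), THF, 0 °C → rt; MeOH quench
Reagents that add atoms: none
Why: Hydroxyl-directed borane reduction: the free hydroxyl forms an alkoxyborane that delivers hydride only to its own α-ester, so C7 becomes CH2OH while the C10 ester next to the PMB ether survives; 4 is silylated at once to forestall γ-lactonisation.

Step 3
Reactants: 4 ethyl (2R,3S)-3,4-dihydroxy-2-[(4-methoxybenzyl)oxy]butanoate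
Product: 6 ethyl (2R,3S)-3-[(tert-butyldimethylsilyl)oxy]-2-[(4-methoxybenzyl)oxy]-4-[(triethylsilyl)oxy]butanoate, via primary TES ether 5 (not isolated)
Conditions: TESCl (1.0 equiv), imidazole, CH2Cl2, −40 °C; then TBSOTf, 2,6-lutidine, −40 → 0 °C
Reagents that add atoms: chlorotriethylsilane, CC[Si](Cl)(CC)CC; tert-butyldimethylsilyl triflate, CC(C)(C)[Si](C)(C)OS(=O)(=O)C(F)(F)F
Why: A silyl chloride at low temperature selects the primary hydroxyl and the triflate then caps the hindered secondary one (sequential silylation); the primary TES/secondary TBS pair lets C7 be unveiled later and puts a non-coordinating group on O8.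

Step 4
Reactants: 6 ethyl (2R,3S)-3-[(tert-butyldimethylsilyl)oxy]-2-[(4-methoxybenzyl)oxy]-4-[(triethylsilyl)oxy]butanoate
Product: 7 (2R,3S)-3-[(tert-butyldimethylsilyl)oxy]-N-methoxy-2-[(4-methoxybenzyl)oxy]-N-methyl-4-[(triethylsilyl)oxy]butanamide
Conditions: MeNH(OMe)·HCl, i-PrMgCl, THF, −20 °C
Reagents that add atoms: N,O-dimethylhydroxylamine hydrochloride, CNOC.Cl
Why: Aminolysis of an ester by the magnesium amide gives the Weinreb amide; at −20 °C the α-alkoxy stereocentre is not enolised.

Step 5
Reactants: 7 (2R,3S)-3-[(tert-butyldimethylsilyl)oxy]-N-methoxy-2-[(4-methoxybenzyl)oxy]-N-methyl-4-[(triethylsilyl)oxy]butanamide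
Product: 8 (4R,5S)-5-[(tert-butyldimethylsilyl)oxy]-2-ethoxy-4-[(4-methoxybenzyl)oxy]-6-[(triethylsilyl)oxy]hex-1-en-3-one
Conditions: ethyl vinyl ether, t-BuLi, THF, −78 → 0 °C; then 7, −78 °C
Reagents that add atoms: ethyl vinyl ether, C=COCC
Why: Weinreb ketone synthesis with 1-ethoxyvinyllithium as a masked acetyl anion; the chelated tetrahedral adduct prevents over-addition and brings in C1 and C2.

Step 6
Reactants: 8 (4R,5S)-5-[(tert-butyldimethylsilyl)oxy]-2-ethoxy-4-[(4-methoxybenzyl)oxy]-6-[(triethylsilyl)oxy]hex-1-en-3-one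
Product: 10 (3R,4R,5S)-5-[(tert-butyldimethylsilyl)oxy]-3-hydroxy-4-[(4-methoxybenzyl)oxy]-3-methyl-6-[(triethylsilyl)oxy]hexan-2-one, via enol ether carbinol 9 (not isolated)
Conditions: MgBr2·OEt2, CH2Cl2, −78 °C; MeMgBr (Et2O), −78 → −40 °C; then 10% aq. citric acid/THF, 0 °C
Reagents that add atoms: methylmagnesium bromide, C[Mg]Br; water, O
Why: Cram-chelate addition: magnesium bridges the C10 carbonyl and the O9 benzylic ether, and methyl enters the face anti to C8, setting the quaternary C10 centre (10R in 39). Buffered aqueous acid then hydrolyses the 1-ethoxyvinyl group to the methyl ketone much faster than it cleaves the silyl ethers.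

Step 7
Reactants: 10 (3R,4R,5S)-5-[(tert-butyldimethylsilyl)oxy]-3-hydroxy-4-[(4-methoxybenzyl)oxy]-3-methyl-6-[(triethylsilyl)oxy]hexan-2-one
Product: 11 (3R,4R,5S)-5-[(tert-butyldimethylsilyl)oxy]-4-[(4-methoxybenzyl)oxy]-3-methyl-3,6-bis[(triethylsilyl)oxy]hexan-2-one
Conditions: TESOTf, 2,6-lutidine, CH2Cl2, −78 → 0 °C
Reagents that add atoms: triethylsilyl triflate, CC[Si](CC)(CC)OS(=O)(=O)C(F)(F)F
Why: Silyl triflate with a hindered pyridine silylates the tertiary hydroxyl without enolising the ketone; O10 must be capped before C7 becomes an aldehyde, or it would close a five-membered lactol.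

Step 8
Reactants: 11 (3R,4R,5S)-5-[(tert-butyldimethylsilyl)oxy]-4-[(4-methoxybenzyl)oxy]-3-methyl-3,6-bis[(triethylsilyl)oxy]hexan-2-one
Product: 12 (2R,3R,4R)-2-[(tert-butyldimethylsilyl)oxy]-3-[(4-methoxybenzyl)oxy]-4-methyl-5-oxo-4-[(triethylsilyl)oxy]hexanal
Conditions: (COCl)2, DMSO, CH2Cl2, −78 → −35 °C; Et3N, −78 → 0 °C
Reagents that add atoms: none
Why: Under Swern conditions a primary triethylsilyl ether is cleaved and oxidised in one operation, while the secondary TBS and tertiary TES ethers are inert (known selective oxidative desilylation); the low temperature protects the C8 centre.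

Step 9
Reactants: 12 (2R,3R,4R)-2-[(tert-butyldimethylsilyl)oxy]-3-[(4-methoxybenzyl)oxy]-4-methyl-5-oxo-4-[(triethylsilyl)oxy]hexanal; 13 methyl acrylate
Product: 14 methyl (4S,5R,6R)-4-[(tert-butyldimethylsilyl)oxy]-3-hydroxy-5-[(4-methoxybenzyl)oxy]-6-methyl-2-methylidene-7-oxo-6-[(triethylsilyl)oxy]octanoate (both C3 epimers)
Conditions: DABCO (1 equiv), 13 (excess, neat), MeOH (cat.), rt, several days
Reagents that add atoms: none
Why: Morita–Baylis–Hillman reaction; α-alkoxy aldehydes are activated electrophiles and the hindered ketone does not react. The new carbinol centre (C7) is erased in step 10, so its configuration does not matter.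

Step 10
Reactants: 14 methyl (4S,5R,6R)-4-[(tert-butyldimethylsilyl)oxy]-3-hydroxy-5-[(4-methoxybenzyl)oxy]-6-methyl-2-methylidene-7-oxo-6-[(triethylsilyl)oxy]octanoate
Product: 15 methyl (2Z,4S,5R,6R)-2-(bromomethyl)-4-[(tert-butyldimethylsilyl)oxy]-5-[(4-methoxybenzyl)oxy]-6-methyl-7-oxo-6-[(triethylsilyl)oxy]oct-2-enoate
Conditions: NBS, Me2S, CH2Cl2, 0 °C → rt
Reagents that add atoms: N-bromosuccinimide, O=C1CCC(=O)N1Br
Why: The sulfonium reagent from NBS and Me2S activates the allylic hydroxyl and bromide returns at the terminal carbon with allylic transposition, the known route from Baylis–Hillman adducts to (Z)-2-(bromomethyl)-2-enoates; this places C8 cis to CH2Br, as the chair transition state of step 13 requires.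

Step 11
Reactants: 16 4-methyl-2(5H)-furanone
Product: 18 (2Z)-N-methoxy-N,3-dimethyl-4-[(triethylsilyl)oxy]but-2-enamide, via hydroxy amide 17 (not isolated)
Conditions: MeNH(OMe)·HCl, AlMe3, CH2Cl2, 0 °C → rt; then TESCl, imidazole, CH2Cl2, 0 °C
Reagents that add atoms: N,O-dimethylhydroxylamine hydrochloride, CNOC.Cl; chlorotriethylsilane, CC[Si](Cl)(CC)CC
Why: Aluminium-amide opening of the lactone keeps the Z geometry that the ring imposes and fixes which end is the acyl carbon (C6) and which the carbinol (C3); immediate silylation prevents relactonisation.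

Step 12
Reactants: 18 (2Z)-N-methoxy-N,3-dimethyl-4-[(triethylsilyl)oxy]but-2-enamide
Product: 19 (2Z)-3-methyl-4-[(triethylsilyl)oxy]but-2-enal
Conditions: i-Bu2AlH, THF, −78 °C
Reagents that add atoms: none
Why: Hydride reduction of a Weinreb amide stops at the chelated hemiaminal and gives the aldehyde on work-up; at −78 °C the Z enal does not isomerise, and it is used at once.

Step 13
Reactants: 15 methyl (2Z,4S,5R,6R)-2-(bromomethyl)-4-[(tert-butyldimethylsilyl)oxy]-5-[(4-methoxybenzyl)oxy]-6-methyl-7-oxo-6-[(triethylsilyl)oxy]oct-2-enoate; 19 (2Z)-3-methyl-4-[(triethylsilyl)oxy]but-2-enal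
Product: 21 cis-6,12-lactone allylic alcohol (C3 CH2OH; 4Z; C11=C13 methylene; 8-OTBS; 9-OPMB; 10-OTES; C1 methyl ketone; C6–C10 as in 39), via open hydroxy ester 20 (not isolated)
Conditions: In powder, THF/H2O (4:1), rt; then CSA (cat.), CH2Cl2/MeOH, 0 °C → rt
Reagents that add atoms: none
Why: Indium-mediated Barbier allylation through a six-membered chair: the (Z)-allylindium with the aldehyde substituent equatorial gives the 6,7-syn adduct (hence the cis lactone). C8 fixes the face, with its hydrogen eclipsing the alkene (1,3-allylic strain), the non-coordinating silyloxy group pointing outward and the aldehyde entering anti to C9, which corresponds to (6S,7S). Acid then closes the γ-lactone from O6 onto the only ester in a 1,4-relationship and methanolyses the primary silyl ether; C3 is still an alcohol and cannot capture O6 as a butenolide.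

Step 14
Reactants: 21 cis-6,12-lactone allylic alcohol
Product: 23 (Z)-C3 carboxylic acid of the cis-lactone (C13 methylene; 8-OTBS; 9-OPMB; 10-OTES; C1 methyl ketone), via (Z)-enal 22 (not isolated)
Conditions: MnO2, CH2Cl2, rt; then NaClO2, NaH2PO4, 2-methyl-2-butene, t-BuOH/H2O, 0 °C
Reagents that add atoms: sodium chlorite, [Na+].[O-]Cl=O
Why: Allylic oxidation with MnO2 followed by Pinnick oxidation; neither touches the electron-poor alkenes, and the Z enal is oxidised without storage so that it cannot isomerise.

Step 15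
Reactants: 23 (Z)-C3 carboxylic acid of the cis-lactone
Product: 24 13-(dimethylamino) adduct of acid 23 (zwitterion; C11 epimers, one drawn)
Conditions: Me2NH (2 M in THF), THF, 0 °C → rt; evaporate
Reagents that add atoms: dimethylamine, CNC
Why: Aza-Michael addition to the α-methylene lactone is the classical reversible mask for this group; it is done at the carboxylate stage, when the dienoate is not electrophilic and no thioester or bromide is present.

Step 16
Reactants: 24 13-(dimethylamino) adduct of acid 23
Product: 25 S-(9-fluorenylmethyl) (Z)-thioester of 24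
Conditions: 9-fluorenylmethanethiol, EDC·HCl, DMAP (5 mol%), CH2Cl2, −10 → 0 °C
Reagents that add atoms: 9-fluorenylmethanethiol, SCC1c2ccccc2-c2ccccc12
Why: Carbodiimide (Steglich-type) thioesterification; the Fm thioester is a base-releasable thioacid precursor, the low temperature and small DMAP charge limit Z-to-E isomerisation, and the amine mask keeps the thiol off C13.

Step 17
Reactants: 25 S-(9-fluorenylmethyl) (Z)-thioester of 24
Product: 29 eleven-membered thiolactone (C3 acyl–S–C2; 4Z; 13-dimethylamino mask; 8-OTBS; 9-OPMB; 10-OTES), via silyl enol ether 26 (not isolated), via bromo ketone 27 (not isolated), via thiocarboxylate 28 (not isolated)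
Conditions: TMSOTf, Et3N, CH2Cl2, −78 → −20 °C; NBS, NaHCO3, THF, −78 °C; AcOH; then DBU, MeCN (1 mM), 0 °C → rt; AcOH
Reagents that add atoms: none
Why: Soft enolisation reaches only the C2 methyl of the C1 ketone (C10 is quaternary), and NBS brominates the silyl enol ether at −78 °C faster than it attacks the weakly basic Mannich-type amine. The bromo ketone is kept as its ammonium acetate and not stored. DBU releases the thiocarboxylate from the Fm thioester by E1cB loss of dibenzofulvene, and S-alkylation by the α-bromo ketone, one of the fastest SN2 pairings, closes the eleven-membered ring at high dilution.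

Step 18
Reactants: 29 eleven-membered thiolactone
Product: 31 ten-membered C1/C3 β-diketone (4Z; 13-dimethylamino mask; 8-OTBS; 9-OPMB; 10-OTES), via episulfide 30 (not isolated)
Conditions: LiBr, i-Pr2NEt, P(OEt)3, MeCN, rt → 50 °C
Reagents that add atoms: none
Why: Proposed new method: the closest known reaction is the Eschenmoser sulfide contraction of open-chain S-(2-oxoalkyl) thiocarboxylates to β-diketones, and here the same acyl shift is asked to operate inside a ring. LiBr activates the C1 carbonyl and i-Pr2NEt removes a C2 proton, the only acidic C–H beside C1 because C10 is quaternary. The C2 enolate carbon attacks the thioester carbonyl C3 two atoms away (3-exo-trig) and gives the lithium alkoxide of episulfide 30. P(OEt)3 takes sulfur from 30 as (EtO)3P=S and the alkoxide collapses to the diketone, so C2–C3 is formed and sulfur leaves the ring. The ten-membered carbocycle therefore arises by contraction of the eleven-membered thiolactone (a 1,2-acyl shift from S to C), not by an end-to-end closure. No stereocentre is formed; C6–C10 lie off the reaction path, and the (Z)-C4=C5 geometry is held by the ring and the cis lactone. The step needs C- rather than O-acylation of the enolate and no attack on the lactone; lithium chelation of the developing β-diketonate and the one-atom sulfur bridge favour the former, and the amine mask removes the only other site open to phosphite, thiolate or enolate.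

Step 19
Reactants: 31 ten-membered C1/C3 β-diketone
Product: 34 furanone alcohol (3,10-oxygen bridge; 8-OH; 9-OPMB; 13-dimethylamino mask), via C10 carbinol 32 (not isolated), via 8-O-TBS furanone 33 (not isolated)
Conditions: TsOH·H2O (1.5 equiv), MeOH/CH2Cl2, 0 °C → rt; then aq. HF, MeCN, 0 °C → rt; NaHCO3
Reagents that add atoms: none
Why: Acid methanolysis removes the tertiary TES ether first; the freed O10 adds to the C3 ketone and the hemiketal dehydrates to the conjugated 3(2H)-furanone (known cyclodehydration of α′-hydroxy-1,3-diketones). HF removes the O8 silyl ether only after the diketone is consumed, so O8 cannot form a transannular ketal.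

Step 20
Reactants: 34 furanone alcohol; 35 methacrylic anhydride
Product: 36 8-O-methacrylate (9-OPMB; 13-dimethylamino mask)
Conditions: Et3N, DMAP (cat.), CH2Cl2, 0 °C → rt
Reagents that add atoms: none
Why: DMAP-catalysed acylation of the only free hydroxyl; O9 is still an ether, so there is no regiochemical issue and no acyl migration, and the masked C13 is inert to the amine bases.

Step 21
Reactants: 36 8-O-methacrylate
Product: 38 α-methylene lactone 9-O-PMB ether, via quaternary ammonium iodide 37 (not isolated)
Conditions: MeI, MeCN, rt; then aq. NaHCO3, EtOAc, rt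
Reagents that add atoms: none
Why: Quaternisation turns the amine into a leaving group and mild base effects E1cB (Hofmann-type) elimination to the exocyclic methylene, the standard unmasking; both C11 epimers converge here.

Step 22
Reactants: 38 α-methylene lactone 9-O-PMB ether
Product: 39 target (6S,7S,8S,9R,10R; 4Z)
Conditions: DDQ, CH2Cl2/pH 7 buffer, 0 °C → rt
Reagents that add atoms: none
Why: DDQ oxidises the electron-rich benzylic ether to an oxocarbenium ion that water hydrolyses; the neutral two-phase medium leaves the three acceptors untouched and does not promote O8-to-O9 acyl migration.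

## Compound list

1 | diethyl L-tartrate | CCOC(=O)[C@H](O)[C@@H](O)C(=O)OCC | starting material
2 | diethyl (4R,5R)-2,2-dibutyl-1,3,2-dioxastannolane-4,5-dicarboxylate (not isolated) | CCOC(=O)[C@@H]1O[Sn](CCCC)(CCCC)O[C@H]1C(=O)OCC | intermediate
3 | diethyl (2R,3R)-2-hydroxy-3-[(4-methoxybenzyl)oxy]butanedioate | CCOC(=O)[C@H](O)[C@@H](OCc1ccc(OC)cc1)C(=O)OCC | intermediate
4 | ethyl (2R,3S)-3,4-dihydroxy-2-[(4-methoxybenzyl)oxy]butanoate | OC[C@H](O)[C@@H](OCc1ccc(OC)cc1)C(=O)OCC | intermediate
5 | ethyl (2R,3S)-3-hydroxy-2-[(4-methoxybenzyl)oxy]-4-[(triethylsilyl)oxy]butanoate (not isolated) | CC[Si](CC)(CC)OC[C@H](O)[C@@H](OCc1ccc(OC)cc1)C(=O)OCC | intermediate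
6 | ethyl (2R,3S)-3-[(tert-butyldimethylsilyl)oxy]-2-[(4-methoxybenzyl)oxy]-4-[(triethylsilyl)oxy]butanoate | CC[Si](CC)(CC)OC[C@H](O[Si](C)(C)C(C)(C)C)[C@@H](OCc1ccc(OC)cc1)C(=O)OCC | intermediate
7 | (2R,3S)-3-[(tert-butyldimethylsilyl)oxy]-N-methoxy-2-[(4-methoxybenzyl)oxy]-N-methyl-4-[(triethylsilyl)oxy]butanamide | CC[Si](CC)(CC)OC[C@H](O[Si](C)(C)C(C)(C)C)[C@@H](OCc1ccc(OC)cc1)C(=O)N(C)OC | intermediate
8 | (4R,5S)-5-[(tert-butyldimethylsilyl)oxy]-2-ethoxy-4-[(4-methoxybenzyl)oxy]-6-[(triethylsilyl)oxy]hex-1-en-3-one | CC[Si](CC)(CC)OC[C@H](O[Si](C)(C)C(C)(C)C)[C@@H](OCc1ccc(OC)cc1)C(=O)C(=C)OCC | intermediate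
9 | (3R,4R,5S)-5-[(tert-butyldimethylsilyl)oxy]-2-ethoxy-4-[(4-methoxybenzyl)oxy]-3-methyl-6-[(triethylsilyl)oxy]hex-1-en-3-ol (not isolated) | CC[Si](CC)(CC)OC[C@H](O[Si](C)(C)C(C)(C)C)[C@@H](OCc1ccc(OC)cc1)[C@@](C)(O)C(=C)OCC | intermediate
10 | (3R,4R,5S)-5-[(tert-butyldimethylsilyl)oxy]-3-hydroxy-4-[(4-methoxybenzyl)oxy]-3-methyl-6-[(triethylsilyl)oxy]hexan-2-one | CC[Si](CC)(CC)OC[C@H](O[Si](C)(C)C(C)(C)C)[C@@H](OCc1ccc(OC)cc1)[C@@](C)(O)C(C)=O | intermediate
11 | (3R,4R,5S)-5-[(tert-butyldimethylsilyl)oxy]-4-[(4-methoxybenzyl)oxy]-3-methyl-3,6-bis[(triethylsilyl)oxy]hexan-2-one | CC[Si](CC)(CC)OC[C@H](O[Si](C)(C)C(C)(C)C)[C@@H](OCc1ccc(OC)cc1)[C@@](C)(O[Si](CC)(CC)CC)C(C)=O | intermediate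
12 | (2R,3R,4R)-2-[(tert-butyldimethylsilyl)oxy]-3-[(4-methoxybenzyl)oxy]-4-methyl-5-oxo-4-[(triethylsilyl)oxy]hexanal | O=C[C@H](O[Si](C)(C)C(C)(C)C)[C@@H](OCc1ccc(OC)cc1)[C@@](C)(O[Si](CC)(CC)CC)C(C)=O | intermediate
13 | methyl acrylate | C=CC(=O)OC | starting material
14 | methyl (4S,5R,6R)-4-[(tert-butyldimethylsilyl)oxy]-3-hydroxy-5-[(4-methoxybenzyl)oxy]-6-methyl-2-methylidene-7-oxo-6-[(triethylsilyl)oxy]octanoate (C3 epimers) | COC(=O)C(=C)C(O)[C@H](O[Si](C)(C)C(C)(C)C)[C@@H](OCc1ccc(OC)cc1)[C@@](C)(O[Si](CC)(CC)CC)C(C)=O | intermediate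
15 | methyl (2Z,4S,5R,6R)-2-(bromomethyl)-4-[(tert-butyldimethylsilyl)oxy]-5-[(4-methoxybenzyl)oxy]-6-methyl-7-oxo-6-[(triethylsilyl)oxy]oct-2-enoate | COC(=O)C(/CBr)=C/[C@H](O[Si](C)(C)C(C)(C)C)[C@@H](OCc1ccc(OC)cc1)[C@@](C)(O[Si](CC)(CC)CC)C(C)=O | intermediate
16 | 4-methyl-2(5H)-furanone | CC1=CC(=O)OC1 | starting material
17 | (2Z)-4-hydroxy-N-methoxy-N,3-dimethylbut-2-enamide (not isolated) | CON(C)C(=O)/C=C(/C)CO | intermediate
18 | (2Z)-N-methoxy-N,3-dimethyl-4-[(triethylsilyl)oxy]but-2-enamide | CON(C)C(=O)/C=C(/C)CO[Si](CC)(CC)CC | intermediate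
19 | (2Z)-3-methyl-4-[(triethylsilyl)oxy]but-2-enal | O=C/C=C(/C)CO[Si](CC)(CC)CC | intermediate
20 | open 6,7-syn hydroxy ester (C6 OH, C12 methyl ester, C3 OTES; not isolated) | CC[Si](CC)(CC)OC/C(C)=C\[C@H](O)[C@H](C(=C)C(=O)OC)[C@H](O[Si](C)(C)C(C)(C)C)[C@@H](OCc1ccc(OC)cc1)[C@@](C)(O[Si](CC)(CC)CC)C(C)=O | intermediate
21 | cis-6,12-lactone allylic alcohol (C3 CH2OH, 4Z, C13 methylene, 8-OTBS, 9-OPMB, 10-OTES, C1 methyl ketone) | OC/C(C)=C\[C@@H]1OC(=O)C(=C)[C@@H]1[C@H](O[Si](C)(C)C(C)(C)C)[C@@H](OCc1ccc(OC)cc1)[C@@](C)(O[Si](CC)(CC)CC)C(C)=O | intermediate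
22 | (Z)-C3 enal of the cis-lactone (not isolated) | O=C/C(C)=C\[C@@H]1OC(=O)C(=C)[C@@H]1[C@H](O[Si](C)(C)C(C)(C)C)[C@@H](OCc1ccc(OC)cc1)[C@@](C)(O[Si](CC)(CC)CC)C(C)=O | intermediate
23 | (Z)-C3 carboxylic acid of the cis-lactone | OC(=O)/C(C)=C\[C@@H]1OC(=O)C(=C)[C@@H]1[C@H](O[Si](C)(C)C(C)(C)C)[C@@H](OCc1ccc(OC)cc1)[C@@](C)(O[Si](CC)(CC)CC)C(C)=O | intermediate
24 | 13-(dimethylamino) adduct of acid 23 (one C11 epimer drawn) | OC(=O)/C(C)=C\[C@@H]1OC(=O)[C@H](CN(C)C)[C@@H]1[C@H](O[Si](C)(C)C(C)(C)C)[C@@H](OCc1ccc(OC)cc1)[C@@](C)(O[Si](CC)(CC)CC)C(C)=O | intermediate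
25 | S-(9-fluorenylmethyl) (Z)-thioester of 24 | O=C(SCC1c2ccccc2-c2ccccc12)/C(C)=C\[C@@H]1OC(=O)[C@H](CN(C)C)[C@@H]1[C@H](O[Si](C)(C)C(C)(C)C)[C@@H](OCc1ccc(OC)cc1)[C@@](C)(O[Si](CC)(CC)CC)C(C)=O | intermediate
26 | C1 trimethylsilyl enol ether of 25 (not isolated) | O=C(SCC1c2ccccc2-c2ccccc12)/C(C)=C\[C@@H]1OC(=O)[C@H](CN(C)C)[C@@H]1[C@H](O[Si](C)(C)C(C)(C)C)[C@@H](OCc1ccc(OC)cc1)[C@@](C)(O[Si](CC)(CC)CC)C(=C)O[Si](C)(C)C | intermediate
27 | C2 bromo ketone of 25 (not isolated) | O=C(SCC1c2ccccc2-c2ccccc12)/C(C)=C\[C@@H]1OC(=O)[C@H](CN(C)C)[C@@H]1[C@H](O[Si](C)(C)C(C)(C)C)[C@@H](OCc1ccc(OC)cc1)[C@@](C)(O[Si](CC)(CC)CC)C(=O)CBr | intermediate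
28 | C3 thiocarboxylic acid bromo ketone (present as its amidinium thiocarboxylate; not isolated) | O=C(S)/C(C)=C\[C@@H]1OC(=O)[C@H](CN(C)C)[C@@H]1[C@H](O[Si](C)(C)C(C)(C)C)[C@@H](OCc1ccc(OC)cc1)[C@@](C)(O[Si](CC)(CC)CC)C(=O)CBr | intermediate
29 | eleven-membered thiolactone (C3 acyl–S–C2, 4Z, 13-dimethylamino mask, 8-OTBS, 9-OPMB, 10-OTES) | CC(C)(C)[Si](C)(C)O[C@H]1[C@H]2[C@@H](CN(C)C)C(=O)O[C@H]2/C=C(/C)C(=O)SCC(=O)[C@](C)(O[Si](CC)(CC)CC)[C@@H]1OCc1ccc(OC)cc1 | intermediate
30 | 2,3-episulfide with C3 hydroxyl (lithium alkoxide in the flask; C2/C3 configuration undefined; not isolated) | CC(C)(C)[Si](C)(C)O[C@H]1[C@H]2[C@@H](CN(C)C)C(=O)O[C@H]2/C=C(/C)C2(O)SC2C(=O)[C@](C)(O[Si](CC)(CC)CC)[C@@H]1OCc1ccc(OC)cc1 | intermediate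
31 | ten-membered C1/C3 β-diketone (4Z, 13-dimethylamino mask, 8-OTBS, 9-OPMB, 10-OTES) | CC(C)(C)[Si](C)(C)O[C@H]1[C@H]2[C@@H](CN(C)C)C(=O)O[C@H]2/C=C(/C)C(=O)CC(=O)[C@](C)(O[Si](CC)(CC)CC)[C@@H]1OCc1ccc(OC)cc1 | intermediate
32 | β-diketone with free C10 hydroxyl (not isolated) | CC(C)(C)[Si](C)(C)O[C@H]1[C@H]2[C@@H](CN(C)C)C(=O)O[C@H]2/C=C(/C)C(=O)CC(=O)[C@](C)(O)[C@@H]1OCc1ccc(OC)cc1 | intermediate
33 | 8-O-TBS furanone (not isolated) | CC(C)(C)[Si](C)(C)O[C@H]1[C@H]2[C@@H](CN(C)C)C(=O)O[C@H]2/C=C(/C)C2=CC(=O)[C@](C)(O2)[C@@H]1OCc1ccc(OC)cc1 | intermediate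
34 | furanone alcohol (8-OH, 9-OPMB, 13-dimethylamino mask) | O[C@H]1[C@H]2[C@@H](CN(C)C)C(=O)O[C@H]2/C=C(/C)C2=CC(=O)[C@](C)(O2)[C@@H]1OCc1ccc(OC)cc1 | intermediate
35 | methacrylic anhydride | C=C(C)C(=O)OC(=O)C(C)=C | starting material
36 | 8-O-methacrylate (9-OPMB, 13-dimethylamino mask) | C=C(C)C(=O)O[C@H]1[C@H]2[C@@H](CN(C)C)C(=O)O[C@H]2/C=C(/C)C2=CC(=O)[C@](C)(O2)[C@@H]1OCc1ccc(OC)cc1 | intermediate
37 | 13-(trimethylammonio) iodide of 36 (not isolated) | C=C(C)C(=O)O[C@H]1[C@H]2[C@@H](C[N+](C)(C)C)C(=O)O[C@H]2/C=C(/C)C2=CC(=O)[C@](C)(O2)[C@@H]1OCc1ccc(OC)cc1.[I-] | intermediate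
38 | α-methylene lactone 9-O-PMB ether | C=C(C)C(=O)O[C@H]1[C@H]2C(=C)C(=O)O[C@H]2/C=C(/C)C2=CC(=O)[C@](C)(O2)[C@@H]1OCc1ccc(OC)cc1 | intermediate
39 | CNP0252578.4, (6S,7S,8S,9R,10R; 4Z) | C=C(C)C(=O)O[C@H]1[C@H]2C(=C)C(=O)O[C@H]2/C=C(/C)C2=CC(=O)[C@](C)(O2)[C@@H]1O | target

## Step count and least certain steps

Total: 22 steps. Longest linear sequence: 20 steps (steps 1–10 and 13–22); the aldehyde 19 takes two steps (11–12).

Step 18 (key step, proposed new method). The acyl shift may stall or go astray: the enolate may acylate on oxygen, the thiolate may form without losing sulfur, or the C4=C5 bond may isomerise through reversible conjugate addition of thiolate or phosphite. The cause would be the strain of reaching the three-membered arrangement inside a ring already holding a Z alkene and a cis lactone. The fallback sets out from 24 and returns at 31. The acid is converted with 1-(methylsulfonyl)benzotriazole and Et3N into the N-acylbenzotriazole F1. F1 is then cyclised at high dilution with MgBr2·OEt2 and i-Pr2NEt in CH2Cl2, a soft-enolisation crossed Claisen acylation of the C2 methyl ketone by C3 that is known between separate ketones and acylbenzotriazoles. This is the end-to-end ten-membered closure the main plan avoids, so a lower yield is expected.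

Step 17. NBS may oxidise the tertiary amine, the amino bromo ketone may quaternise itself before cyclising, or the lactone may be silylated and brominated at C11. All three come from carrying the amine mask through the bromination. The fallback sets out from 23 and returns at 29, with the mask added only after ring closure. The acid is thioesterified with 9-fluorenylmethanethiol and diisopropylcarbodiimide, without amine base so the thiol does not add to C13, to give the Fm thioester F2. TMSOTf/Et3N then NBS gives the amine-free, isolable bromo ketone F3. DBU at 1 mM closes it to the thiolactone with free methylene F4. Me2NH in THF at −20 °C then adds to C13 faster than it attacks the hindered enoyl thioester and gives 29.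

Step 13. Facial selectivity may be poor (aldehyde entering anti to O8 instead of anti to C9, which would invert C6 and C7 together), or the allylindium may add to the C1 ketone within the same molecule. The cause is that only the C8 substituents steer the chair. The fallback sets out from 15 and returns at 21. Borylation with B2pin2 and Pd2(dba)3 (cat.) gives the (Z)-allyl pinacol boronate F5. Its allylboration of 19, catalysed by a chiral BINOL-derived phosphoric acid, proceeds through the same Zimmerman–Traxler chair (6,7-syn) but under catalyst control of the face, and does not touch ketones. The same acid methanolysis as in step 13 then gives 21.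

Step 6. Chelation control may erode if magnesium binds the enol-ether oxygen in place of O9, or methyl may add in conjugate fashion to the ethoxy enone. The fallback sets out from 7 and returns at 10. Ethynylmagnesium bromide with a cold acidic quench gives the ynone F6, which has no second donor oxygen. MeMgBr with MgBr2·OEt2 in CH2Cl2 adds under chelation to give the propargylic carbinol F7. Ph3PAuNTf2-catalysed Markovnikov hydration in aqueous dioxane gives 10.

Step 9. Conversion may be slow and C8 may epimerise during long exposure to the amine; the cause is the hindered α-silyloxy aldehyde. The fallback sets out from 12 and returns at 14. Hydroalumination of methyl propiolate with i-Bu2AlH and N-methylmorpholine N-oxide gives the α-(methoxycarbonyl)vinylalane, which adds to 12 at 0 °C within hours (a known route to the same adducts). This fallback makes no new compound (F0).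

## Further compounds

F1 | step 18 | N-acylbenzotriazole of acid 24 | O=C(n1nnc2ccccc21)/C(C)=C\[C@@H]1OC(=O)[C@H](CN(C)C)[C@@H]1[C@H](O[Si](C)(C)C(C)(C)C)[C@@H](OCc1ccc(OC)cc1)[C@@](C)(O[Si](CC)(CC)CC)C(C)=O
F2 | step 17 | S-(9-fluorenylmethyl) thioester of 23 (free methylene) | O=C(SCC1c2ccccc2-c2ccccc12)/C(C)=C\[C@@H]1OC(=O)C(=C)[C@@H]1[C@H](O[Si](C)(C)C(C)(C)C)[C@@H](OCc1ccc(OC)cc1)[C@@](C)(O[Si](CC)(CC)CC)C(C)=O
F3 | step 17 | C2 bromo ketone of F2 | O=C(SCC1c2ccccc2-c2ccccc12)/C(C)=C\[C@@H]1OC(=O)C(=C)[C@@H]1[C@H](O[Si](C)(C)C(C)(C)C)[C@@H](OCc1ccc(OC)cc1)[C@@](C)(O[Si](CC)(CC)CC)C(=O)CBr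
F4 | step 17 | eleven-membered thiolactone with free C13 methylene | CC(C)(C)[Si](C)(C)O[C@H]1[C@H]2C(=C)C(=O)O[C@H]2/C=C(/C)C(=O)SCC(=O)[C@](C)(O[Si](CC)(CC)CC)[C@@H]1OCc1ccc(OC)cc1
F5 | step 13 | (Z)-allyl pinacol boronate corresponding to 15 | COC(=O)C(/CB1OC(C)(C)C(C)(C)O1)=C/[C@H](O[Si](C)(C)C(C)(C)C)[C@@H](OCc1ccc(OC)cc1)[C@@](C)(O[Si](CC)(CC)CC)C(C)=O
F6 | step 6 | (4R,5S)-5-[(tert-butyldimethylsilyl)oxy]-4-[(4-methoxybenzyl)oxy]-6-[(triethylsilyl)oxy]hex-1-yn-3-one | CC[Si](CC)(CC)OC[C@H](O[Si](C)(C)C(C)(C)C)[C@@H](OCc1ccc(OC)cc1)C(=O)C#C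
F7 | step 6 | (3S,4R,5S)-5-[(tert-butyldimethylsilyl)oxy]-4-[(4-methoxybenzyl)oxy]-3-methyl-6-[(triethylsilyl)oxy]hex-1-yn-3-ol | CC[Si](CC)(CC)OC[C@H](O[Si](C)(C)C(C)(C)C)[C@@H](OCc1ccc(OC)cc1)[C@@](C)(O)C#C
F0 | step 9 | none | none
A1 | alternative 1 | C7–C10 methyl ketone (C9 OTBS, C8 OPMB, C7 OTES) | CC(=O)[C@H](O[Si](C)(C)C(C)(C)C)[C@@H](OCc1ccc(OC)cc1)CO[Si](CC)(CC)CC
A2 | alternative 1 | (Z)-4-[(tert-butyldiphenylsilyl)oxy]-2-methylbut-2-enoic acid | OC(=O)/C(C)=C\CO[Si](c1ccccc1)(c1ccccc1)C(C)(C)C
A3 | alternative 1 | 1-(2,2-dimethoxyethyl)-2-isocyanobenzene | COC(OC)Cc1ccccc1[N+]#[C-]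
A4 | alternative 1 | α-acyloxy anilide holding C1, C10 and the C3 ester | COC(OC)Cc1ccccc1NC(=O)[C@](C)(OC(=O)/C(C)=C\CO[Si](c1ccccc1)(c1ccccc1)C(C)(C)C)[C@H](O[Si](C)(C)C(C)(C)C)[C@@H](OCc1ccc(OC)cc1)CO[Si](CC)(CC)CC
A5 | alternative 2 | C8/C9 dialdehyde with furanone and amine-masked cis lactone | O=C[C@H]1[C@@H](CN(C)C)C(=O)O[C@H]1/C=C(/C)C1=CC(=O)[C@@](C)(C=O)O1
A6 | alternative 2 | ten-membered 8,9-diol | O[C@H]1[C@H]2[C@@H](CN(C)C)C(=O)O[C@H]2/C=C(/C)C2=CC(=O)[C@](C)(O2)[C@@H]1O
A7 | alternative 3 | seco S-ethyl thioester with terminal alkyne and free C10 hydroxyl | CCSC(=O)[C@](C)(O)[C@H](O[Si](C)(C)C(C)(C)C)[C@@H](OCc1ccc(OC)cc1)[C@H]1C(=C)C(=O)O[C@H]1/C=C(/C)C#C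
A8 | alternative 3 | ten-membered ynone with free C10 hydroxyl | COc1ccc(CO[C@H]2[C@H]3C(=C)C(=O)O[C@H]3/C=C(/C)C#CC(=O)[C@](C)(O)[C@@H]2O[Si](C)(C)C(C)(C)C)cc1
A9 | alternative 3 | protected target core (8-OPMB, 9-OTBS) | COc1ccc(CO[C@H]2[C@H]3C(=C)C(=O)O[C@H]3/C=C(/C)C3=CC(=O)[C@](C)(O3)[C@@H]2O[Si](C)(C)C(C)(C)C)cc1
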